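**Strategy.** Numbering: C1 ketone, C2 (carrying the C7 hydroxymethyl), C3, C4 (propanoate), C5 (isopropyl), C6 (hydroxytiglate) of the cyclohexenone ring. The plan cuts the C1–C6 bond: these two neighbouring ring carbons both carry oxygen, so they can be joined by reductive coupling of two aldehydes. In one operation SmI2 closes the six-membered ring, forms C1–C6 and sets the C6 carbinol trans to the C5 isopropyl group; the C1 carbinol is then oxidised to the enone. The precursor is an acyclic (2Z)-hex-2-enedial with the C4 oxygen as a PMB ether, the C7 oxygen as a TBS ether and the anti C4/C5 pair set by allylboration.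

Key step: step 9

Assumption 1: (R)-TRIP, (R)-3,3'-bis(2,4,6-triisopropylphenyl)-1,1'-binaphthyl-2,2'-diyl hydrogen phosphate, is taken to direct the allyl group to the Re face of ynal 8, as it does with aryl and alkenyl aldehydes; if the sense proves opposite, (S)-TRIP is used.
Assumption 2: metal alkoxides formed before an aqueous quench are taken as protonated in the work-up of the same step and carry no number.
Abbreviations: TBS = tert-butyldimethylsilyl, PMB = 4-methoxybenzyl.

**Route**

Step 1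
Reactants: 1 2-methylpropanal (isobutyraldehyde); 2 vinylmagnesium bromide
Product: 3 4-methylpent-1-en-3-ol (racemic)
Conditions: THF, 0 °C; aq. NH4Cl
Reagents that add atoms: none
Why: Grignard 1,2-addition to an aldehyde; the carbinol centre forms racemic, which does not matter because it is lost in step 2.

Step 2
Reactants: 3 4-methylpent-1-en-3-ol; 4 bis(pinacolato)diboron
Product: 5 4,4,5,5-tetramethyl-2-[(2E)-4-methylpent-2-en-1-yl]-1,3,2-dioxaborolane
Conditions: Pd(MeCN)4(BF4)2 (5 mol %), DMSO/MeOH (1:1), 50 °C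
Reagents that add atoms: none
Why: Palladium-catalysed allylic C–OH borylation through an η3-allylpalladium intermediate; boron should enter at the unhindered terminus and the syn-allyl complex should give the (E)-alkene.

Step 3
Reactants: 6 tert-butyldimethyl(prop-2-yn-1-yloxy)silane
Product: 8 4-[(tert-butyldimethylsilyl)oxy]but-2-ynal, via lithium acetylide 7 (not isolated)
Conditions: n-BuLi, THF, −78 °C; DMF, −78 to 0 °C; inverse quench into aq. KH2PO4/MTBE, 0 °C
Reagents that add atoms: N,N-dimethylformamide, CN(C)C=O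
Why: Formylation of a lithium acetylide with DMF; the buffered inverse quench keeps the liberated dimethylamine from adding to the ynal.

Step 4
Reactants: 8 4-[(tert-butyldimethylsilyl)oxy]but-2-ynal; 5 (E)-allylboronate
Product: 10 (3R,4R)-7-[(tert-butyldimethylsilyl)oxy]-3-(propan-2-yl)hept-1-en-5-yn-4-ol, via pinacol borate 9 (not isolated)
Conditions: (R)-TRIP (5 mol %), 4 Å MS, toluene, −40 °C; aq. NaHCO3
Reagents that add atoms: none
Why: Chiral phosphoric acid-catalysed allylboration of an aldehyde; the closed chair transition state should turn the (E)-boronate into the anti C4/C5 pair, and the (R)-acid, hydrogen-bonded to the boronate oxygen and the formyl hydrogen, should expose the Re face to give the (3R,4R) isomer.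

Step 5
Reactants: 10 (3R,4R)-homoallylic propargylic alcohol
Product: 12 (3R,4R,5Z)-7-[(tert-butyldimethylsilyl)oxy]-6-iodo-3-(propan-2-yl)hepta-1,5-dien-4-ol, via cyclic vinylalanate 11 (not isolated)
Conditions: NaAlH2(OCH2CH2OMe)2, THF, 0 °C to rt; EtOAc; I2, THF, −78 to 0 °C; aq. Na2S2O3/KNaC4H4O6
Reagents that add atoms: iodine, II
Why: Hydroxyl-directed trans-hydroalumination of a propargylic alcohol followed by iodinolysis with retention; the five-membered oxa-aluminacycle should fix aluminium, and hence iodine, on C2 cis to C4, which defines the (Z)-alkene.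

Step 6
Reactants: 12 (Z)-iodo alcohol
Product: 13 tert-butyl({(2Z,4R,5R)-2-iodo-4-[(4-methoxyphenyl)methoxy]-5-(propan-2-yl)hepta-2,6-dien-1-yl}oxy)dimethylsilane
Conditions: NaH, PMBCl, Bu4NI (cat.), DMF, 0 °C to rt
Reagents that add atoms: 4-methoxybenzyl chloride, COc1ccc(CCl)cc1
Why: Williamson etherification of the sodium alkoxide; no stereocentre is touched, and a benzyl-type ether is chosen because its alkoxide is a poor leaving group in step 9.

Step 7
Reactants: 13 (Z)-iodo PMB ether
Product: 15 (2Z,4R,5R)-2-{[(tert-butyldimethylsilyl)oxy]methyl}-4-[(4-methoxyphenyl)methoxy]-5-(propan-2-yl)hepta-2,6-dienal, via vinyllithium 14 (not isolated)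
Conditions: t-BuLi (2.1 equiv), Et2O, −78 °C; DMF, −78 °C; AcOH, −78 °C
Reagents that add atoms: N,N-dimethylformamide, CN(C)C=O
Why: Iodine–lithium exchange with retention of alkene geometry and formylation of the vinyllithium with DMF; the PMB oxygen can chelate lithium, and the low temperature should suppress silyl migration from the C7 oxygen.

Step 8
Reactants: 15 (Z)-enal with terminal vinyl group
Product: 17 (2Z,4S,5S)-2-{[(tert-butyldimethylsilyl)oxy]methyl}-4-[(4-methoxyphenyl)methoxy]-5-(propan-2-yl)hex-2-enedial, via vicinal diol 16 (not isolated)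
Conditions: OsO4 (2 mol %), NaIO4 (4 equiv), 2,6-lutidine, dioxane/H2O (3:1), rt
Reagents that add atoms: osmium tetroxide, O=[Os](=O)(=O)=O; sodium periodate, [Na+].[O-]I(=O)(=O)=O
Why: Lemieux–Johnson oxidation (osmium-catalysed dihydroxylation, then periodate cleavage); OsO4 should choose the monosubstituted, electron-richer vinyl group over the conjugated trisubstituted enal alkene, the lutidine buffer should spare the C5 centre, and the dialdehyde is taken into step 9 without storage.

Step 9
Reactants: 17 (Z)-enal dialdehyde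
Product: 18 (1R,2S,5S,6R)-3-{[(tert-butyldimethylsilyl)oxy]methyl}-5-[(4-methoxyphenyl)methoxy]-6-(propan-2-yl)cyclohex-3-ene-1,2-diol
Conditions: SmI2 (2.5 equiv, 0.1 M in THF, slow addition), t-BuOH (3 equiv), THF (0.01 M), −78 °C; aq. NaHCO3
Reagents that add atoms: none
Why: Electron transfer from divalent samarium to the enal gives an allyl-type ketyl bound to trivalent samarium, whose C1 terminus attacks the samarium-activated C6 aldehyde; a second electron transfer and protonation by tert-butanol deliver the diol. The closest known reaction type is the SmI2 pinacol cyclisation of 1,6-dialdehydes to cis-cyclohexane-1,2-diols, and low-valent titanium pinacol closures show that an enal can be one partner. The cyclohexene ring closes in the 6-exo-trig mode (C1 onto the C6 carbonyl carbon, oxygen outside the ring); closure through C3 would need a four-membered ring. C6 is set in a half-chair with the C5 isopropyl group equatorial and the cis C4 OPMB group axial, so the C6 oxygen should go equatorial, trans to isopropyl, the axial alternative clashing 1,3-diaxially with OPMB; C1 is set cis to the C6 oxygen because one samarium bridges both oxygens, and it is removed in step 10 in any case. The step needs C–C bond formation to outrun a second reduction of the enal ketyl, which would expel the C4 oxygen: the benzyl-type ether is a poor leaving group, the (Z)-geometry and allylic 1,3-strain hold C6 over C1, and −78 °C, high dilution and slow addition of SmI2 keep the reductant concentration low.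

Step 10
Reactants: 18 cis-diol
Product: 19 (4S,5R,6R)-2-{[(tert-butyldimethylsilyl)oxy]methyl}-6-hydroxy-4-[(4-methoxyphenyl)methoxy]-5-(propan-2-yl)cyclohex-2-en-1-one
Conditions: MnO2 (activated, 20 equiv), CH2Cl2, rt
Reagents that add atoms: none
Why: MnO2 oxidation of an allylic alcohol; the saturated C6 carbinol is not activated and should remain, so the C1 centre is erased and the C6 centre is kept.

Step 11
Reactants: 20 [(tert-butyldimethylsilyl)oxy]acetaldehyde; 21 ethyl 2-(triphenyl-λ5-phosphanylidene)propanoate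
Product: 22 ethyl (2E)-4-[(tert-butyldimethylsilyl)oxy]-2-methylbut-2-enoate
Conditions: CH2Cl2, 40 °C
Reagents that add atoms: none
Why: Wittig olefination with a stabilised α-methyl ylide, which should give the (E)-trisubstituted enoate.

Step 12
Reactants: 22 ethyl ester
Product: 23 (2E)-4-[(tert-butyldimethylsilyl)oxy]-2-methylbut-2-enoic acid
Conditions: LiOH, THF/MeOH/H2O, 0 °C to rt; 1 M HCl to pH 4, 0 °C
Reagents that add atoms: lithium hydroxide, [Li+].[OH-]
Why: Ester saponification; a primary TBS ether tolerates LiOH and a brief, cold, mildly acidic work-up.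

Step 13
Reactants: 23 silyl-protected hydroxytiglic acid; 19 hydroxy enone
Product: 25 (1R,5S,6S)-3-{[(tert-butyldimethylsilyl)oxy]methyl}-5-[(4-methoxyphenyl)methoxy]-2-oxo-6-(propan-2-yl)cyclohex-3-en-1-yl (2E)-4-[(tert-butyldimethylsilyl)oxy]-2-methylbut-2-enoate, via mixed anhydride 24 (not isolated)
Conditions: 2,4,6-Cl3C6H2COCl, Et3N, toluene, rt; then 19, DMAP, toluene, rt
Reagents that add atoms: none
Why: Yamaguchi esterification; DMAP should attack the unhindered acyl carbon of the mixed anhydride and pass it to the C6 hydroxyl, and the C6 configuration (equatorial, trans to the C5 isopropyl group) is the stable one should any enolisation occur.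

Step 14
Reactants: 25 C6 ester with C4 PMB ether
Product: 26 (1R,5S,6S)-3-{[(tert-butyldimethylsilyl)oxy]methyl}-5-hydroxy-2-oxo-6-(propan-2-yl)cyclohex-3-en-1-yl (2E)-4-[(tert-butyldimethylsilyl)oxy]-2-methylbut-2-enoate
Conditions: DDQ, CH2Cl2/pH 7 buffer (10:1), 0 °C
Reagents that add atoms: none
Why: Oxidative cleavage of a PMB ether with DDQ by hydride abstraction from the benzylic position; esters, silyl ethers and the enone should be inert.

Step 15
Reactants: 26 C4 alcohol
Product: 27 (1R,5S,6S)-3-{[(tert-butyldimethylsilyl)oxy]methyl}-2-oxo-6-(propan-2-yl)-5-(propanoyloxy)cyclohex-3-en-1-yl (2E)-4-[(tert-butyldimethylsilyl)oxy]-2-methylbut-2-enoate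
Conditions: (EtCO)2O, pyridine, DMAP (cat.), CH2Cl2, 0 °C to rt
Reagents that add atoms: propanoic anhydride, CCC(=O)OC(=O)CC
Why: DMAP-catalysed acylation of the secondary C4 alcohol with an anhydride; no stereocentre is touched.

Step 16
Reactants: 27 bis-silyl ether
Product: 28 (1R,5S,6S)-3-(hydroxymethyl)-2-oxo-6-(propan-2-yl)-5-(propanoyloxy)cyclohex-3-en-1-yl (2E)-4-hydroxy-2-methylbut-2-enoate (CNP0285949.1)
Conditions: HF·pyridine, pyridine/THF, 0 °C to rt
Reagents that add atoms: none
Why: Fluoride-mediated cleavage of both primary TBS ethers under buffered acidic conditions, which should avoid the acyl migration and elimination that basic fluoride can cause.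

**Compound list**

1 | 2-methylpropanal (isobutyraldehyde) | CC(C)C=O | starting material
2 | vinylmagnesium bromide | C=C[Mg]Br | starting material
3 | 4-methylpent-1-en-3-ol (racemic) | C=CC(O)C(C)C | intermediate
4 | bis(pinacolato)diboron | CC1(C)OB(OC1(C)C)B1OC(C)(C)C(C)(C)O1 | starting material
5 | 4,4,5,5-tetramethyl-2-[(2E)-4-methylpent-2-en-1-yl]-1,3,2-dioxaborolane | CC(C)/C=C/CB1OC(C)(C)C(C)(C)O1 | intermediate
6 | tert-butyldimethyl(prop-2-yn-1-yloxy)silane | C#CCO[Si](C)(C)C(C)(C)C | starting material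
7 | {3-[(tert-butyldimethylsilyl)oxy]prop-1-yn-1-yl}lithium (not isolated) | [Li]C#CCO[Si](C)(C)C(C)(C)C | intermediate
8 | 4-[(tert-butyldimethylsilyl)oxy]but-2-ynal | O=CC#CCO[Si](C)(C)C(C)(C)C | intermediate
9 | pinacol borate of 10, O–B(pin) on the C4 oxygen (not isolated) | CC(C)(C)[Si](C)(C)OCC#C[C@H](OB1OC(C)(C)C(C)(C)O1)[C@H](C(C)C)C=C | intermediate
10 | (3R,4R)-7-[(tert-butyldimethylsilyl)oxy]-3-(propan-2-yl)hept-1-en-5-yn-4-ol | CC(C)(C)[Si](C)(C)OCC#C[C@H](O)[C@H](C(C)C)C=C | intermediate
11 | sodium salt of the cyclic vinylalanate (five-membered O–Al–C2=C3–C4 ring, two 2-methoxyethoxy groups on aluminium; not isolated) | [Na+].COCCO[Al-]1(OCCOC)O[C@H]([C@H](C(C)C)C=C)C=C1CO[Si](C)(C)C(C)(C)C | intermediate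
12 | (3R,4R,5Z)-7-[(tert-butyldimethylsilyl)oxy]-6-iodo-3-(propan-2-yl)hepta-1,5-dien-4-ol | CC(C)(C)[Si](C)(C)OC/C(I)=C/[C@H](O)[C@H](C(C)C)C=C | intermediate
13 | tert-butyl({(2Z,4R,5R)-2-iodo-4-[(4-methoxyphenyl)methoxy]-5-(propan-2-yl)hepta-2,6-dien-1-yl}oxy)dimethylsilane | CC(C)(C)[Si](C)(C)OC/C(I)=C/[C@H](OCc1ccc(OC)cc1)[C@H](C(C)C)C=C | intermediate
14 | vinyllithium from 13, lithium in place of iodine with geometry retained (not isolated) | [Li]/C(CO[Si](C)(C)C(C)(C)C)=C\[C@H](OCc1ccc(OC)cc1)[C@H](C(C)C)C=C | intermediate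
15 | (2Z,4R,5R)-2-{[(tert-butyldimethylsilyl)oxy]methyl}-4-[(4-methoxyphenyl)methoxy]-5-(propan-2-yl)hepta-2,6-dienal | O=C/C(CO[Si](C)(C)C(C)(C)C)=C\[C@H](OCc1ccc(OC)cc1)[C@H](C(C)C)C=C | intermediate
16 | 6,7-diol of 15, C4 and C5 as in 15, both epimers at the new carbinol (not isolated) | O=C/C(CO[Si](C)(C)C(C)(C)C)=C\[C@H](OCc1ccc(OC)cc1)[C@H](C(C)C)C(O)CO | intermediate
17 | (2Z,4S,5S)-2-{[(tert-butyldimethylsilyl)oxy]methyl}-4-[(4-methoxyphenyl)methoxy]-5-(propan-2-yl)hex-2-enedial | O=C/C(CO[Si](C)(C)C(C)(C)C)=C\[C@H](OCc1ccc(OC)cc1)[C@H](C(C)C)C=O | intermediate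
18 | (1R,2S,5S,6R)-3-{[(tert-butyldimethylsilyl)oxy]methyl}-5-[(4-methoxyphenyl)methoxy]-6-(propan-2-yl)cyclohex-3-ene-1,2-diol | COc1ccc(CO[C@H]2C=C(CO[Si](C)(C)C(C)(C)C)[C@H](O)[C@H](O)[C@H]2C(C)C)cc1 | intermediate
19 | (4S,5R,6R)-2-{[(tert-butyldimethylsilyl)oxy]methyl}-6-hydroxy-4-[(4-methoxyphenyl)methoxy]-5-(propan-2-yl)cyclohex-2-en-1-one | COc1ccc(CO[C@H]2C=C(CO[Si](C)(C)C(C)(C)C)C(=O)[C@H](O)[C@H]2C(C)C)cc1 | intermediate
20 | [(tert-butyldimethylsilyl)oxy]acetaldehyde | O=CCO[Si](C)(C)C(C)(C)C | starting material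
21 | ethyl 2-(triphenyl-λ5-phosphanylidene)propanoate | CCOC(=O)C(C)=P(c1ccccc1)(c1ccccc1)c1ccccc1 | starting material
22 | ethyl (2E)-4-[(tert-butyldimethylsilyl)oxy]-2-methylbut-2-enoate | CCOC(=O)/C(C)=C/CO[Si](C)(C)C(C)(C)C | intermediate
23 | (2E)-4-[(tert-butyldimethylsilyl)oxy]-2-methylbut-2-enoic acid | OC(=O)/C(C)=C/CO[Si](C)(C)C(C)(C)C | intermediate
24 | mixed anhydride of 23 with 2,4,6-trichlorobenzoic acid (not isolated) | O=C(OC(=O)/C(C)=C/CO[Si](C)(C)C(C)(C)C)c1c(Cl)cc(Cl)cc1Cl | intermediate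
25 | (1R,5S,6S)-3-{[(tert-butyldimethylsilyl)oxy]methyl}-5-[(4-methoxyphenyl)methoxy]-2-oxo-6-(propan-2-yl)cyclohex-3-en-1-yl (2E)-4-[(tert-butyldimethylsilyl)oxy]-2-methylbut-2-enoate | COc1ccc(CO[C@H]2C=C(CO[Si](C)(C)C(C)(C)C)C(=O)[C@H](OC(=O)/C(C)=C/CO[Si](C)(C)C(C)(C)C)[C@H]2C(C)C)cc1 | intermediate
26 | (1R,5S,6S)-3-{[(tert-butyldimethylsilyl)oxy]methyl}-5-hydroxy-2-oxo-6-(propan-2-yl)cyclohex-3-en-1-yl (2E)-4-[(tert-butyldimethylsilyl)oxy]-2-methylbut-2-enoate | O[C@H]1C=C(CO[Si](C)(C)C(C)(C)C)C(=O)[C@H](OC(=O)/C(C)=C/CO[Si](C)(C)C(C)(C)C)[C@H]1C(C)C | intermediate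
27 | (1R,5S,6S)-3-{[(tert-butyldimethylsilyl)oxy]methyl}-2-oxo-6-(propan-2-yl)-5-(propanoyloxy)cyclohex-3-en-1-yl (2E)-4-[(tert-butyldimethylsilyl)oxy]-2-methylbut-2-enoate | CCC(=O)O[C@H]1C=C(CO[Si](C)(C)C(C)(C)C)C(=O)[C@H](OC(=O)/C(C)=C/CO[Si](C)(C)C(C)(C)C)[C@H]1C(C)C | intermediate
28 | (1R,5S,6S)-3-(hydroxymethyl)-2-oxo-6-(propan-2-yl)-5-(propanoyloxy)cyclohex-3-en-1-yl (2E)-4-hydroxy-2-methylbut-2-enoate | CCC(=O)O[C@H]1C=C(CO)C(=O)[C@H](OC(=O)/C(C)=C/CO)[C@H]1C(C)C | target

**Count**

Total steps: 16. Longest linear sequence: 13 steps (steps 1, 2, 4–10, 13–16).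

**Steps most likely to fail**

1. Step 9 (key step). The enal ketyl may take up a second electron before the ring closes, which expels the C4 ether oxygen; ketyls may also pair between molecules, or facial control at C6 may erode. Fallback, setting out from 15 and coming back at 18: the formyl group of 15 is methylenated with Ph3P=CH2 (THF, −78 to 0 °C) to give the triene tert-butyl({(2E,4R,5R)-2-ethenyl-4-[(4-methoxyphenyl)methoxy]-5-(propan-2-yl)hepta-2,6-dien-1-yl}oxy)dimethylsilane F1. Ring-closing metathesis with the second-generation Grubbs catalyst (CH2Cl2, 40 °C) then joins C1 and C6 as an alkene and gives the cyclohexa-1,3-diene tert-butyl({(5R,6R)-6-[(4-methoxyphenyl)methoxy]-5-(propan-2-yl)cyclohexa-1,3-dien-2-yl}methoxy)dimethylsilane F2. OsO4 (cat.) with N-methylmorpholine N-oxide in acetone/water should dihydroxylate the disubstituted C1=C6 alkene from the face opposite to the C4 and C5 substituents and give 18.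

2. Step 4. Uncatalysed addition of the boronate to the very electrophilic, sterically slim ynal may compete with the acid-bound pathway and lower the enantiomeric purity. Fallback, setting out from 6 and coming back at 12: acetylide 7, made from 6 as in step 3, is trapped with paraformaldehyde to give 4-[(tert-butyldimethylsilyl)oxy]but-2-yn-1-ol F3. NaAlH2(OCH2CH2OMe)2 and then I2, through the cyclic vinylalanate F4, give (2Z)-4-[(tert-butyldimethylsilyl)oxy]-3-iodobut-2-en-1-ol F5, and MnO2 (CH2Cl2, rt) gives (2Z)-4-[(tert-butyldimethylsilyl)oxy]-3-iodobut-2-enal F6. This is an enal, an aldehyde class for which the phosphoric acid catalysis is well established. Allylboration of F6 with 5 under (R)-TRIP gives the pinacol borate F7, whose hydrolysis gives 12, so that step 5 is no longer needed.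

3. Step 10. The C1 hydroxyl is pseudo-axial, so its oxidation may be slow, and MnO2 then has time to cleave the cis-glycol. Fallback, setting out from 18 and coming back at 25: 18 is heated with Bu2SnO (toluene, reflux, removal of water) to give the dibutylstannylene acetal F8. This is acylated in the same flask by mixed anhydride 24 at the equatorial C6 oxygen to give the C6 monoester (1R,2S,5S,6S)-3-{[(tert-butyldimethylsilyl)oxy]methyl}-2-hydroxy-5-[(4-methoxyphenyl)methoxy]-6-(propan-2-yl)cyclohex-3-en-1-yl (2E)-4-[(tert-butyldimethylsilyl)oxy]-2-methylbut-2-enoate F9. Dess–Martin periodinane (NaHCO3, CH2Cl2) then oxidises the free C1 hydroxyl and gives 25.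

**Further compounds**

F1 | step 9 | tert-butyl({(2E,4R,5R)-2-ethenyl-4-[(4-methoxyphenyl)methoxy]-5-(propan-2-yl)hepta-2,6-dien-1-yl}oxy)dimethylsilane | C=C/C(CO[Si](C)(C)C(C)(C)C)=C\[C@H](OCc1ccc(OC)cc1)[C@H](C(C)C)C=C
F2 | step 9 | tert-butyl({(5R,6R)-6-[(4-methoxyphenyl)methoxy]-5-(propan-2-yl)cyclohexa-1,3-dien-2-yl}methoxy)dimethylsilane | COc1ccc(CO[C@H]2C=C(CO[Si](C)(C)C(C)(C)C)C=C[C@H]2C(C)C)cc1
F3 | step 4 | 4-[(tert-butyldimethylsilyl)oxy]but-2-yn-1-ol | OCC#CCO[Si](C)(C)C(C)(C)C
F4 | step 4 | sodium salt of the cyclic vinylalanate from F3 (not isolated) | [Na+].COCCO[Al-]1(OCCOC)OCC=C1CO[Si](C)(C)C(C)(C)C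
F5 | step 4 | (2Z)-4-[(tert-butyldimethylsilyl)oxy]-3-iodobut-2-en-1-ol | OC/C=C(\I)CO[Si](C)(C)C(C)(C)C
F6 | step 4 | (2Z)-4-[(tert-butyldimethylsilyl)oxy]-3-iodobut-2-enal | O=C/C=C(\I)CO[Si](C)(C)C(C)(C)C
F7 | step 4 | pinacol borate of 12, O–B(pin) on the C4 oxygen (not isolated) | CC(C)(C)[Si](C)(C)OC/C(I)=C/[C@H](OB1OC(C)(C)C(C)(C)O1)[C@H](C(C)C)C=C
F8 | step 10 | dibutylstannylene acetal of 18, 2,2-dibutyl-1,3,2-dioxastannolane across the C1 and C6 oxygens (not isolated) | COc1ccc(CO[C@H]2C=C(CO[Si](C)(C)C(C)(C)C)[C@@H]3O[Sn](CCCC)(CCCC)O[C@@H]3[C@H]2C(C)C)cc1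
F9 | step 10 | (1R,2S,5S,6S)-3-{[(tert-butyldimethylsilyl)oxy]methyl}-2-hydroxy-5-[(4-methoxyphenyl)methoxy]-6-(propan-2-yl)cyclohex-3-en-1-yl (2E)-4-[(tert-butyldimethylsilyl)oxy]-2-methylbut-2-enoate | COc1ccc(CO[C@H]2C=C(CO[Si](C)(C)C(C)(C)C)[C@H](O)[C@H](OC(=O)/C(C)=C/CO[Si](C)(C)C(C)(C)C)[C@H]2C(C)C)cc1
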